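**Retrosynthetic overview**
1. C8=O is the key C–O bond. The target comes from its 19-lauroyloxy-7,8-didehydro precursor. The C7≡C8 alkyne stands in for the base-sensitive β,γ-enone through both Wittig steps and is hydrated last, steered by the neighbouring laurate.
2. The C19 O–acyl bond comes from enzymatic lauroylation of the only primary OH of 7,8-didehydroloroxanthin.
3. C11=C12 (Wittig) joins a left C15 enyne phosphonium salt to an ε-C25 apo-12'-carotenal. C11'=C12' (Wittig) joins an ε-C15 phosphonium salt to the C10-dialdehyde.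
4. The left C15 unit comes from syn-hydroalkynylation of but-2-yne-1,4-diol with the ring alkyne made from actinol enol triflate; this fixes the C9=C10 geometry and brings in O19. The ε-C15 unit comes from (R)-α-ionone by C3'–H hydroxylation (C–O), vinyl Grignard addition and PPh3·HBr.
5. No ring is formed. Both six-membered rings are bought intact: the β-ring with C3 from actinol, the ε-ring with C6' from (R)-α-ionone.

Assumption: (4R,6R)-actinol, fermentation-grade (R)-α-ionone (≥98 % ee) and the C10-dialdehyde are taken as catalogue chemicals; carotenoid numbering is used in the comments; Wittig E/Z mixtures are equilibrated to the all-trans isomers drawn.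

**Step 1**
Reactants: 1 (4R,6R)-4-hydroxy-2,2,6-trimethylcyclohexanone [(4R,6R)-actinol]
Product: 2 (4R,6R)-2,2,6-trimethyl-4-(triethylsilyloxy)cyclohexanone
Conditions: TESCl, imidazole, CH2Cl2, 0 °C → rt
Reagents that add atoms: chlorotriethylsilane, CC[Si](Cl)(CC)CC
Why: Silyl ether protection of the only OH; TES survives LDA, Zn and Pd but is lost without an extra step in the acidic MeOH of step 5, and the carbinol centre (future C3, R) is untouched.

**Step 2**
Reactants: 2 (4R,6R)-2,2,6-trimethyl-4-(triethylsilyloxy)cyclohexanone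
Product: 4 (4R)-2,6,6-trimethyl-4-(triethylsilyloxy)cyclohex-1-en-1-yl trifluoromethanesulfonate, via lithium enolate 3 (not isolated)
Conditions: LDA, THF, −78 → 0 °C; PhNTf2, 0 °C → rt
Reagents that add atoms: N-phenylbis(trifluoromethanesulfonimide), O=S(=O)(N(c1ccccc1)S(=O)(=O)C(F)(F)F)C(F)(F)F
Why: Enol triflate formation; the other α-carbon is quaternary, so only one tetrasubstituted enolate and triflate can form, the methyl-bearing centre is erased on purpose, and the silyloxy centre (γ to the enolate carbon, no E1cB path) is retained.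

**Step 3**
Reactants: 4 enol triflate; 5 ethynylmagnesium bromide
Product: 7 {[(1R)-4-ethynyl-3,5,5-trimethylcyclohex-3-en-1-yl]oxy}triethylsilane, via ethynylzinc bromide 6 (not isolated)
Conditions: 5, ZnBr2, THF, 0 °C; then 4, Pd(PPh3)4 (5 mol %), 50 °C
Reagents that add atoms: ethynylmagnesium bromide 5, C#C[Mg]Br
Why: Negishi alkynylation; the ethynylzinc reagent delivers the free C7≡C8–H unit to the hindered vinyl triflate without a silyl cap and de-cap sequence and leaves the TES ether alone.

**Step 4**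
Reactants: 7 ring alkyne; 8 but-2-yne-1,4-diol
Product: 9 (2Z)-2-{[(4R)-2,6,6-trimethyl-4-(triethylsilyloxy)cyclohex-1-en-1-yl]ethynyl}but-2-ene-1,4-diol (both CH2OH groups cis)
Conditions: 8 (3 equiv), Pd(OAc)2 (5 mol %), tris(2,6-dimethoxyphenyl)phosphine (5 mol %), THF, rt
Reagents that add atoms: none
Why: Pd-catalysed alkyne–alkyne cross-addition (Trost hydroalkynylation); the symmetrical, propargylically oxygenated acceptor removes any regiochemical issue, and syn addition of alkynyl–H places C19 and C11 cis, which is the C9=C10 geometry of the target.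

**Step 5**
Reactants: 9 C15 enyne diol
Product: 10 {(2Z)-3-(hydroxymethyl)-5-[(4R)-4-hydroxy-2,6,6-trimethylcyclohex-1-en-1-yl]pent-2-en-4-yn-1-yl}triphenylphosphonium bromide
Conditions: PPh3·HBr (1.05 equiv), MeOH, 0 °C → rt, dark
Reagents that add atoms: triphenylphosphine hydrobromide, [Br-].c1ccc(cc1)[PH+](c1ccccc1)c1ccccc1
Why: SN1-type allylic phosphonium salt formation as for classical C15 carotenoid salts; only the C11 hydroxyl gives a cation extended through C9 into the enyne (the C19 cation is a bare cross-conjugated allyl cation), PPh3 traps the primary terminus irreversibly, any 2,5-dihydrofuran from the cis-diol is re-opened by PPh3·HBr, and the acidic MeOH removes the TES group in the same pot.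

**Step 6**
Reactants: 11 (R)-α-ionone
Product: 12 (3R,6R)-3-hydroxy-α-ionone, (3E)-4-[(1R,4R)-4-hydroxy-2,6,6-trimethylcyclohex-2-en-1-yl]but-3-en-2-one
Conditions: trans-3-selective P450 monooxygenase (BM3 variant), NADP+ (cat.), glucose dehydrogenase, D-glucose, air, KPi pH 7.5, 25 °C
Reagents that add atoms: dioxygen, O=O
Why: Enzymatic allylic C–H hydroxylation (H-abstraction/oxygen rebound); the enzyme attacks C3–H on the ring face opposite the C6 side chain, so the 6R substrate gives only the 3,6-trans (3R,6R) alcohol, which sets C3'.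

**Step 7**
Reactants: 12 (3R,6R)-3-hydroxy-α-ionone; 13 vinylmagnesium bromide
Product: 14 (1E)-1-[(1R,4R)-4-hydroxy-2,6,6-trimethylcyclohex-2-en-1-yl]-3-methylpenta-1,4-dien-3-ol (carbinol epimers, inconsequential)
Conditions: 13 (2.5 equiv), THF, −30 → 0 °C; aq. NH4Cl
Reagents that add atoms: vinylmagnesium bromide 13, C=C[Mg]Br
Why: 1,2-Grignard addition to the methyl enone; the first equivalent only deprotonates the 3-OH, the low temperature avoids γ-deprotonation at C6', and the new carbinol centre is destroyed in step 8.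

**Step 8**
Reactants: 14 vinyl carbinol
Product: 15 {(2E,4E)-5-[(1R,4R)-4-hydroxy-2,6,6-trimethylcyclohex-2-en-1-yl]-3-methylpenta-2,4-dien-1-yl}triphenylphosphonium bromide
Conditions: PPh3·HBr (1.0 equiv), CH2Cl2, 0 °C → rt
Reagents that add atoms: triphenylphosphine hydrobromide, [Br-].c1ccc(cc1)[PH+](c1ccccc1)c1ccccc1
Why: Allylic transposition to the phosphonium salt (SN1', vinyl-ionol type); the tertiary bis-allylic alcohol ionises far faster than the secondary ring allylic alcohol, so with one equivalent of the weak acid in a non-solvolysing solvent C3' is neither substituted nor epimerised.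

**Step 9**
Reactants: 15 ε-C15 phosphonium bromide; 16 (2E,4E,6E)-2,7-dimethylocta-2,4,6-trienedial
Product: 18 (3R,6R)-3-hydroxy-12'-apo-ε-caroten-12'-al (all-E), via ε-C15 ylide 17 (not isolated)
Conditions: 16 (2.5 equiv), NaOMe, CH2Cl2/MeOH, 0 °C → rt; heptane, 80 °C (Z → E); crystallise
Reagents that add atoms: none
Why: Wittig olefination; the excess of the symmetrical dialdehyde enforces mono-olefination, free hydroxyls are tolerated by NaOMe, and the hindered 11'-Z isomer relaxes thermally to E.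

**Step 10**
Reactants: 10 left C15 phosphonium bromide; 18 ε-C25 aldehyde
Product: 20 (3R,3'R,6'R)-7,8-didehydro-β,ε-carotene-3,19,3'-triol (7,8-didehydroloroxanthin), via left C15 ylide 19 (not isolated)
Conditions: NaOMe (1.2 equiv), CH2Cl2/MeOH, 0 °C → rt, Ar, dark; EtOH, 70 °C (Z → E); crystallise
Reagents that add atoms: none
Why: Wittig olefination forming C11=C12; with O19 as free hydroxyl or alkoxide the ylide has no leaving group for vinylogous elimination, the alkyne is inert to the base, and C6'–H is not epimerised by alkoxide at rt (these carotenoids survive saponification).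

**Step 11**
Reactants: 20 triol; 21 vinyl laurate
Product: 22 (3R,3'R,6'R)-3,3'-dihydroxy-7,8-didehydro-β,ε-caroten-19-yl dodecanoate
Conditions: 21 (1.3 equiv), immobilised Candida antarctica lipase B, MTBE, 30 °C, dark
Reagents that add atoms: vinyl laurate 21, CCCCCCCCCCCC(=O)OC=C
Why: Lipase-catalysed irreversible transesterification; the unhindered primary allylic 19-OH is acylated far faster than the two ring secondary alcohols, so no protecting groups are needed.

**Step 12**
Reactants: 22 19-laurate of the 7,8-didehydro carotenoid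
Product: 24 (3R,3'R,6'R)-3,3'-dihydroxy-8-oxo-7,8-dihydro-β,ε-caroten-19-yl dodecanoate (target), via C8 enol 23 (not isolated)
Conditions: (JohnPhos)Au(MeCN)SbF6 (3 mol %), H2O (5 equiv), 2,6-di-tert-butylpyridine (5 mol %), 1,4-dioxane, 25 °C, Ar, dark; then I2 (0.5 mol %), CH2Cl2/hexane, diffuse light; crystallise
Reagents that add atoms: water, O
Why: Proposed new method: laurate-relayed Au(I) hydration of a carotenoid 7,8-alkyne – the silver-free, acid-buffered soft π-acid binds the in-plane π bond of C7≡C8 (orthogonal to the polyene), the geminal C19 laurate C=O attacks C8 6-exo-dig anti to gold, water opens the cyclic acyloxonium at the acyl carbon and returns the ester to O19 (the other collapse mode, an 8-enol ester, would pass its acyl group to the adjacent 19-OH and converge), protodeauration at C7 gives enol 23, and kinetic α-protonation at C7 gives the ketone with C5=C6 still in the ring; the tether, reinforced by polyene stabilisation of positive charge at C8, puts oxygen on C8 rather than giving the Rupe-type C7 ketone, it works for either C9=C10 isomer because ester and alkyne are geminal, no stereocentre is touched, and I2 equilibration settles the enone in the C8/C11-trans geometry; closest known reaction type: neighbouring-acyloxy-assisted gold-catalysed regioselective hydration of propargylic and homopropargylic esters, not yet shown on a 2-alkynylallyl ester or a cross-conjugated polyenyne.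

**Compound list**
1 | (4R,6R)-4-hydroxy-2,2,6-trimethylcyclohexanone (actinol) | O=C1[C@H](C)C[C@@H](O)CC1(C)C | starting material
2 | (4R,6R)-2,2,6-trimethyl-4-(triethylsilyloxy)cyclohexanone | O=C1[C@H](C)C[C@@H](O[Si](CC)(CC)CC)CC1(C)C | intermediate
3 | lithium enolate of 2 | [Li+].[O-]C1=C(C)C[C@@H](O[Si](CC)(CC)CC)CC1(C)C | intermediate (not isolated)
4 | (4R)-2,6,6-trimethyl-4-(triethylsilyloxy)cyclohex-1-en-1-yl triflate | FC(F)(F)S(=O)(=O)OC1=C(C)C[C@@H](O[Si](CC)(CC)CC)CC1(C)C | intermediate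
5 | ethynylmagnesium bromide | C#C[Mg]Br | starting material
6 | ethynylzinc bromide | C#C[Zn]Br | intermediate (not isolated)
7 | {[(1R)-4-ethynyl-3,5,5-trimethylcyclohex-3-en-1-yl]oxy}triethylsilane | C#CC1=C(C)C[C@@H](O[Si](CC)(CC)CC)CC1(C)C | intermediate
8 | but-2-yne-1,4-diol | OCC#CCO | starting material
9 | (2Z)-2-{[(4R)-2,6,6-trimethyl-4-(triethylsilyloxy)cyclohex-1-en-1-yl]ethynyl}but-2-ene-1,4-diol | OC\C(=C/CO)C#CC1=C(C)C[C@@H](O[Si](CC)(CC)CC)CC1(C)C | intermediate
10 | left C15 enyne phosphonium bromide | [Br-].OC\C(=C/C[P+](c1ccccc1)(c1ccccc1)c1ccccc1)C#CC1=C(C)C[C@@H](O)CC1(C)C | intermediate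
11 | (R)-α-ionone | CC(=O)/C=C/[C@H]1C(C)=CCCC1(C)C | starting material
12 | (3R,6R)-3-hydroxy-α-ionone | CC(=O)/C=C/[C@H]1C(C)=C[C@H](O)CC1(C)C | intermediate
13 | vinylmagnesium bromide | C=C[Mg]Br | starting material
14 | (3R,6R)-3-hydroxy-vinyl-α-ionol (carbinol epimers) | C=CC(C)(O)/C=C/[C@H]1C(C)=C[C@H](O)CC1(C)C | intermediate
15 | ε-C15 phosphonium bromide | [Br-].c1ccc(cc1)[P+](c1ccccc1)(c1ccccc1)C/C=C(C)/C=C/[C@H]1C(C)=C[C@H](O)CC1(C)C | intermediate
16 | (2E,4E,6E)-2,7-dimethylocta-2,4,6-trienedial | O=C/C(C)=C/C=C/C=C(C)/C=O | starting material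
17 | ε-C15 ylide | c1ccc(cc1)P(c1ccccc1)(c1ccccc1)=C/C=C(C)/C=C/[C@H]1C(C)=C[C@H](O)CC1(C)C | intermediate (not isolated)
18 | (3R,6R)-3-hydroxy-12'-apo-ε-caroten-12'-al | O=C/C(C)=C/C=C/C=C(C)/C=C/C=C(C)/C=C/[C@H]1C(C)=C[C@H](O)CC1(C)C | intermediate
19 | left C15 ylide | OC\C(=C/C=P(c1ccccc1)(c1ccccc1)c1ccccc1)C#CC1=C(C)C[C@@H](O)CC1(C)C | intermediate (not isolated)
20 | (3R,3'R,6'R)-7,8-didehydro-β,ε-carotene-3,19,3'-triol | OC\C(=C/C=C/C(C)=C/C=C/C=C(C)/C=C/C=C(C)/C=C/[C@H]1C(C)=C[C@H](O)CC1(C)C)C#CC1=C(C)C[C@@H](O)CC1(C)C | intermediate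
21 | vinyl laurate (ethenyl dodecanoate) | CCCCCCCCCCCC(=O)OC=C | starting material
22 | 19-dodecanoate of 20 | CCCCCCCCCCCC(=O)OC\C(=C/C=C/C(C)=C/C=C/C=C(C)/C=C/C=C(C)/C=C/[C@H]1C(C)=C[C@H](O)CC1(C)C)C#CC1=C(C)C[C@@H](O)CC1(C)C | intermediate
23 | C8 enol (8-hydroxy-7-ene tautomer of 24) | CCCCCCCCCCCC(=O)OC\C(=C/C=C/C(C)=C/C=C/C=C(C)/C=C/C=C(C)/C=C/[C@H]1C(C)=C[C@H](O)CC1(C)C)\C(O)=C\C1=C(C)C[C@@H](O)CC1(C)C | intermediate (not isolated)
24 | siphonaxanthin 19-dodecanoate (CNP0415583.1) | CCCCCCCCCCCC(=O)OC\C(=C/C=C/C(C)=C/C=C/C=C(C)/C=C/C=C(C)/C=C/[C@H]1C(C)=C[C@H](O)CC1(C)C)C(=O)CC1=C(C)C[C@@H](O)CC1(C)C | target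

**Step count**
Total steps: 12. Longest linear sequence: 8 (steps 1–5, 10, 11, 12).

**Three steps most likely to fail**

Step 12 (the new step).
- Risk: gold may bind or isomerise the polyene, or turnover may stall at the hindered alkyne.
- Fallback: known chemistry (tethered hydrosilylation followed by Tamao–Fleming oxidation, which converts a homopropargylic alcohol into a β-hydroxy ketone). It sets out from triol 20 and comes back at target 24.
- The primary 19-OH of 20 is silylated selectively with Me2SiHCl/Et3N (CH2Cl2, −78 °C) to 19-O-(dimethylsilyl)-7,8-didehydroloroxanthin F1.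
- Karstedt's catalyst (THF, rt) then effects 5-exo-dig syn-hydrosilylation to the C8-silylated 2,2-dimethyl-1,2-oxasilolane F2.
- H2O2/KF/KHCO3 (THF/MeOH, 0 °C) oxidises the C8–Si bond to give siphonaxanthin F3.
- Lipase B with vinyl laurate 21 acylates the primary 19-OH of F3 to give 24.

Step 5.
- Risk: the cis-1,4-diol may end as the 2,5-dihydrofuran, or C9=C10 may scramble in the cation.
- Fallback: the polarity of the C11=C12 olefination is reversed, so no cation is made next to the cis-CH2OH. It sets out from alkyne 7 and aldehyde 18 and comes back at triol 20.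
- Alkyne 7 is added under the same Pd(OAc)2/phosphine catalysis to commercial methyl 4-hydroxybut-2-ynoate. The regiodefined adduct lactonises to 4-(ring-ethynyl)furan-2(5H)-one F4.
- DIBAL-H (1.1 equiv, CH2Cl2, −78 °C) gives the lactol F5.
- In parallel, 18 is reduced (NaBH4, EtOH, 0 °C) to (3R,6R)-12'-apo-ε-carotene-3,12'-diol F6, which PPh3·HBr (CH2Cl2, 0 °C) converts into the ε-C25 phosphonium bromide F7.
- Wittig reaction of F7 with lactol F5 (NaOMe, CH2Cl2/MeOH) opens the lactol and gives 3-O-triethylsilyl-7,8-didehydroloroxanthin F8.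
- PPTS/MeOH desilylates F8 to 20.

Step 4.
- Risk: the unactivated acceptor may be too sluggish, the donor may homodimerise, or Pd may induce furan formation.
- Fallback: hydrometalation followed by cross-coupling. It sets out from diol 8 (with alkyne 7) and comes back at 9.
- Pd-catalysed syn-hydrostannation of 8 (Bu3SnH, PdCl2(PPh3)2, THF) gives (E)-2-(tributylstannyl)but-2-ene-1,4-diol F9.
- Iododestannylation (I2, CH2Cl2, 0 °C) gives (E)-2-iodobut-2-ene-1,4-diol F10.
- Sonogashira coupling of F10 with 7 (Pd(PPh3)4, CuI, Et3N, rt) gives 9 with retention of geometry.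

**Further compounds**
F1 | step 12 | 19-O-(dimethylsilyl)-7,8-didehydroloroxanthin | C[SiH](C)OC\C(=C/C=C/C(C)=C/C=C/C=C(C)/C=C/C=C(C)/C=C/[C@H]1C(C)=C[C@H](O)CC1(C)C)C#CC1=C(C)C[C@@H](O)CC1(C)C
F2 | step 12 | 2,2-dimethyl-1,2-oxasilolane (Si on C8, O on C19, exocyclic C7=C8 and C9=C10) | C[Si]1(C)OC\C(=C/C=C/C(C)=C/C=C/C=C(C)/C=C/C=C(C)/C=C/[C@H]2C(C)=C[C@H](O)CC2(C)C)\C1=C/C1=C(C)C[C@@H](O)CC1(C)C
F3 | step 12 | siphonaxanthin, (3R,3'R,6'R)-3,19,3'-trihydroxy-7,8-dihydro-β,ε-caroten-8-one | OC\C(=C/C=C/C(C)=C/C=C/C=C(C)/C=C/C=C(C)/C=C/[C@H]1C(C)=C[C@H](O)CC1(C)C)C(=O)CC1=C(C)C[C@@H](O)CC1(C)C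
F4 | step 5 | 4-{[(4R)-2,6,6-trimethyl-4-(triethylsilyloxy)cyclohex-1-en-1-yl]ethynyl}furan-2(5H)-one | O=C1OCC(=C1)C#CC1=C(C)C[C@@H](O[Si](CC)(CC)CC)CC1(C)C
F5 | step 5 | 4-{[(4R)-2,6,6-trimethyl-4-(triethylsilyloxy)cyclohex-1-en-1-yl]ethynyl}-2,5-dihydrofuran-2-ol (anomers) | OC1OCC(=C1)C#CC1=C(C)C[C@@H](O[Si](CC)(CC)CC)CC1(C)C
F6 | step 5 | (3R,6R)-12'-apo-ε-carotene-3,12'-diol | OC/C(C)=C/C=C/C=C(C)/C=C/C=C(C)/C=C/[C@H]1C(C)=C[C@H](O)CC1(C)C
F7 | step 5 | [(3R,6R)-3-hydroxy-12'-apo-ε-caroten-12'-yl]triphenylphosphonium bromide | [Br-].c1ccc(cc1)[P+](c1ccccc1)(c1ccccc1)C/C(C)=C/C=C/C=C(C)/C=C/C=C(C)/C=C/[C@H]1C(C)=C[C@H](O)CC1(C)C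
F8 | step 5 | 3-O-triethylsilyl-7,8-didehydroloroxanthin | OC\C(=C/C=C/C(C)=C/C=C/C=C(C)/C=C/C=C(C)/C=C/[C@H]1C(C)=C[C@H](O)CC1(C)C)C#CC1=C(C)C[C@@H](O[Si](CC)(CC)CC)CC1(C)C
F9 | step 4 | (E)-2-(tributylstannyl)but-2-ene-1,4-diol | OC\C(=C/CO)[Sn](CCCC)(CCCC)CCCC
F10 | step 4 | (E)-2-iodobut-2-ene-1,4-diol | OC\C(=C/CO)I
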